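The target is an unbranched decamethylene chain (C1–C10, numbered from the 3,5-dimethoxyphenyl ring) ending in a phenyl ring, with no functional group on the chain. The route rests on disconnecting the C6–C7 bond between two plain methylenes. It exploits that C6 can be stored as the terminal carbon of a hex-5-enyl side chain (C5=C6) on the dimethoxybenzene ring. One-pot anti-Markovnikov hydroboration turns C6 into a primary alkylborane, and a palladium-catalysed alkyl–alkyl Suzuki coupling with (4-bromobutyl)benzene (C7–C10 plus phenyl) forges C6–C7 and leaves no trace of the handle. The precursor, 1-(hex-5-enyl)-3,5-dimethoxybenzene, comes in one step from 3,5-dimethoxybenzyl bromide.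

Key step: step 2

Remark on the chemistry: the target has no stereocentre and no double-bond geometry, so no stereochemical control is needed. All starting materials (1, 2, 5) and 9-BBN are assumed to be purchased.

Step 1
Reactants: 1 5-bromopent-1-ene; 2 3,5-dimethoxybenzyl bromide
Product: 4 1-(hex-5-en-1-yl)-3,5-dimethoxybenzene, via pent-4-enylmagnesium bromide 3 (not isolated)
Conditions: 1, Mg, THF, rt → 40 °C; then 2, Li2CuCl4 (3 mol %), THF, −20 °C → rt
Reagents that add atoms: none
Why: Kochi-type copper-catalysed Grignard alkylation, in which the cuprate formed from 3 should displace the activated benzylic bromide of 2 faster than halogen–metal exchange can occur, while the remote terminal alkene and the aryl methyl ethers are inert; no stereocentre is formed.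

Step 2
Reactants: 4 1-(hex-5-en-1-yl)-3,5-dimethoxybenzene; 5 (4-bromobutyl)benzene
Product: 7 1-(3,5-dimethoxyphenyl)-10-phenyldecane, via B-alkyl-9-BBN borane 6 (not isolated)
Conditions: 9-BBN (0.5 M in THF, 1.05 equiv), 0 °C → rt; then 5 (1.2 equiv), Pd(OAc)2 (4 mol %), PCy3 (8 mol %), K3PO4·H2O (1.3 equiv), THF, rt
Reagents that add atoms: none
Why: 9-BBN should add syn across C5=C6 of 4 through a four-centre transition state that places boron on the terminal C6, giving 6; PCy3-ligated Pd(0) then inserts into the C–Br bond of 5 by an SN2-type oxidative addition, the hydroxide-activated borate of 6 transfers its primary alkyl group to palladium, and reductive elimination forms the C6–C7 σ bond. The closest known reaction type is the B-alkyl Suzuki–Miyaura alkyl–alkyl coupling of primary alkyl bromides bearing β-hydrogens with alkyl-9-BBN reagents under Pd/PCy3 catalysis at room temperature. No ring is closed and no stereocentre is created. The step needs three selectivities: terminal regiochemistry in the hydroboration, which the bulky 9-BBN and the monosubstituted alkene secure; transfer of the primary hexyl group in preference to the hindered secondary bicyclic B–C bonds; and C–C reductive elimination in preference to β-hydride elimination, which the bulky, electron-rich PCy3 and the mild temperature favour. The two arenes and the methyl ethers carry no bond that Pd(0) or the borane can attack, so only the alkene and the C–Br bond react.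

Compound list
1 | 5-bromopent-1-ene | C=CCCCBr | starting material
2 | 3,5-dimethoxybenzyl bromide (1-(bromomethyl)-3,5-dimethoxybenzene) | COc1cc(CBr)cc(OC)c1 | starting material
3 | pent-4-enylmagnesium bromide | C=CCCC[Mg]Br | intermediate
4 | 1-(hex-5-en-1-yl)-3,5-dimethoxybenzene | COc1cc(CCCCC=C)cc(OC)c1 | intermediate
5 | (4-bromobutyl)benzene | BrCCCCc1ccccc1 | starting material
6 | 9-[6-(3,5-dimethoxyphenyl)hexyl]-9-borabicyclo[3.3.1]nonane | COc1cc(CCCCCCB2C3CCCC2CCC3)cc(OC)c1 | intermediate
7 | 1-(3,5-dimethoxyphenyl)-10-phenyldecane (1,3-dimethoxy-5-(10-phenyldecyl)benzene) | COc1cc(CCCCCCCCCCc2ccccc2)cc(OC)c1 | target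

Total step count: 2
Longest linear sequence: 2 steps (1 → 4 → 7)

Steps most likely to fail (the route has only two steps, so both are ranked and there is no third):

1. Step 2. The alkylpalladium(II) species formed from 5 may undergo β-hydride elimination before transmetalation. Transmetalation of the alkylborate may also be slow if the water content of the base is wrong, and PCy3 or the borane may be oxidised by adventitious air; each would stall the coupling. Fallback (sets out from 4, returns at 7; the polarity of the two chains is reversed and copper replaces palladium): compound 4 would be hydroborated with 9-BBN to borane 6 and oxidised with NaOH/H2O2 to 6-(3,5-dimethoxyphenyl)hexan-1-ol F1. Appel bromination (CBr4, PPh3, CH2Cl2, 0 °C) should convert this alcohol into 1-(6-bromohexyl)-3,5-dimethoxybenzene F2. Separately, 5 would be treated with Mg in THF to give 4-phenylbutylmagnesium bromide F3, and Li2CuCl4-catalysed Kochi coupling of this Grignard reagent with the bromide (THF, −20 °C → rt) should form the same C6–C7 bond and give 7.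

2. Step 1. Halogen–magnesium exchange or single-electron transfer between the Grignard reagent and the benzylic bromide may lead to Wurtz-type homocoupling of either partner and so consume both. Fallback (sets out from 2, uses 1, returns at 4; the benzylic carbon becomes the nucleophile): bromide 2 would be displaced with sodium benzenesulfinate (DMF, rt) to give 1,3-dimethoxy-5-[(phenylsulfonyl)methyl]benzene F4. Deprotonation with n-BuLi (THF, −78 °C) should give lithium (3,5-dimethoxyphenyl)(phenylsulfonyl)methanide F5, which would be alkylated with 1 to give racemic 1,3-dimethoxy-5-[1-(phenylsulfonyl)hex-5-en-1-yl]benzene F6. Reductive desulfonylation (Mg, MeOH, rt → 50 °C) should then remove the sulfonyl group without touching the terminal alkene and deliver 4.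

Further compounds
F1 | step 2 | 6-(3,5-dimethoxyphenyl)hexan-1-ol | COc1cc(CCCCCCO)cc(OC)c1
F2 | step 2 | 1-(6-bromohexyl)-3,5-dimethoxybenzene | COc1cc(CCCCCCBr)cc(OC)c1
F3 | step 2 | 4-phenylbutylmagnesium bromide | Br[Mg]CCCCc1ccccc1
F4 | step 1 | 1,3-dimethoxy-5-[(phenylsulfonyl)methyl]benzene | COc1cc(CS(=O)(=O)c2ccccc2)cc(OC)c1
F5 | step 1 | lithium (3,5-dimethoxyphenyl)(phenylsulfonyl)methanide | [Li+].COc1cc([CH-]S(=O)(=O)c2ccccc2)cc(OC)c1
F6 | step 1 | racemic 1,3-dimethoxy-5-[1-(phenylsulfonyl)hex-5-en-1-yl]benzene | COc1cc(C(CCCC=C)S(=O)(=O)c2ccccc2)cc(OC)c1
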